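**Retrosynthetic overview**
- Aryl–C1 ketone bond: 2,6-bis(allyloxy)-4-methoxyphenyllithium plus a C1 Weinreb amide, as the last C–C bond; phenols are freed by Pd(0), the C9 alcohol by fluoride.
- C12=C13 (Z): Wittig of the (Z)-hex-3-enyl ylide with a C7–C12 E-enal. C10=C11 (E): formyl-ylide Wittig on an α-silyloxy aldehyde. C6=C7 (Z): Wittig of a 5-carboxypentyl ylide with a β-silyloxy aldehyde.
- C9 stereocentre: ketoreductase reduction of ethyl 4-(PMB-oxy)-3-oxobutanoate, which supplies C7–C10.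
- No ring is formed in the route; the only ring (the arene) is bought as 5-methoxyresorcinol.

Assumption: the carbinol carbon (C9 of the C18 chain) is (R) by CIP analysis of the given SMILES; an (R)-selective ketoreductase is taken from a commercial screening panel.

**Route**

Step 1
Reactants: 1 ethyl 4-chloro-3-oxobutanoate; 2 4-methoxybenzyl alcohol
Product: 3 ethyl 4-[(4-methoxybenzyl)oxy]-3-oxobutanoate
Conditions: NaH (2.2 equiv), THF, 0 °C → rt; aq. HCl work-up
Reagents that add atoms: none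
Why: Williamson-type SN2 displacement of the activated chloride by the PMB alkoxide while the keto ester is masked as its sodium enolate.

Step 2
Reactants: 3 ethyl 4-[(4-methoxybenzyl)oxy]-3-oxobutanoate
Product: 4 ethyl (R)-3-hydroxy-4-[(4-methoxybenzyl)oxy]butanoate
Conditions: (R)-selective ketoreductase (NADPH-dependent alcohol dehydrogenase class), NADP+ (cat.), iPrOH (15% v/v), 0.1 M K-phosphate pH 7.0, MgSO4 (1 mM), 30 °C
Reagents that add atoms: none
Why: Biocatalytic asymmetric ketone reduction: the ketoreductase delivers hydride to one face of the β-keto ester (a privileged substrate class), setting the future C9 as (R), with isopropanol/acetone cofactor recycling.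

Step 3
Reactants: 4 ethyl (R)-3-hydroxy-4-[(4-methoxybenzyl)oxy]butanoate
Product: 5 ethyl (R)-3-[(tert-butyldimethylsilyl)oxy]-4-[(4-methoxybenzyl)oxy]butanoate
Conditions: TBSCl, imidazole, DMF, rt
Reagents that add atoms: tert-butyldimethylsilyl chloride, CC(C)(C)[Si](C)(C)Cl
Why: Imidazole-promoted silylation of the secondary alcohol; the stereocentre is not touched.

Step 4
Reactants: 5 ethyl (R)-3-[(tert-butyldimethylsilyl)oxy]-4-[(4-methoxybenzyl)oxy]butanoate
Product: 6 (R)-3-[(tert-butyldimethylsilyl)oxy]-4-[(4-methoxybenzyl)oxy]butanal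
Conditions: DIBAL-H (1.1 equiv), CH2Cl2, −78 °C; MeOH, Rochelle salt
Reagents that add atoms: none
Why: Partial ester reduction: the tetrahedral aluminium hemiacetal is stable at −78 °C and gives the aldehyde only on work-up.

Step 5
Reactants: 6 (R)-3-[(tert-butyldimethylsilyl)oxy]-4-[(4-methoxybenzyl)oxy]butanal; 7 (5-carboxypentyl)triphenylphosphonium bromide
Product: 9 (R,Z)-9-[(tert-butyldimethylsilyl)oxy]-10-[(4-methoxybenzyl)oxy]dec-6-enoic acid, via carboxylate phosphonium ylide 8 (not isolated)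
Conditions: 7 (1.6 equiv), NaHMDS (3.1 equiv), THF, 0 °C; then 6, −78 °C → rt; 1 M HCl to pH 4 at 0 °C
Reagents that add atoms: none
Why: Z-selective Wittig olefination with a salt-free non-stabilised ylide (kinetic cis-oxaphosphetane) sets the 6Z alkene, and the low temperature suppresses β-elimination of the silyloxy group.

Step 6
Reactants: 9 (R,Z)-9-[(tert-butyldimethylsilyl)oxy]-10-[(4-methoxybenzyl)oxy]dec-6-enoic acid
Product: 11 (R,Z)-9-[(tert-butyldimethylsilyl)oxy]-N-methoxy-10-[(4-methoxybenzyl)oxy]-N-methyldec-6-enamide, via acyl imidazole 10 (not isolated)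
Conditions: CDI (1.2 equiv), CH2Cl2, rt, 1 h; then MeNH(OMe)·HCl (1.5 equiv), rt
Reagents that add atoms: N,O-dimethylhydroxylamine hydrochloride, CNOC.Cl
Why: CDI activation followed by aminolysis gives the Weinreb amide, which carries C1 as a latent ketone through the following steps.

Step 7
Reactants: 11 (R,Z)-9-[(tert-butyldimethylsilyl)oxy]-N-methoxy-10-[(4-methoxybenzyl)oxy]-N-methyldec-6-enamide
Product: 12 (R,Z)-9-[(tert-butyldimethylsilyl)oxy]-10-hydroxy-N-methoxy-N-methyldec-6-enamide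
Conditions: DDQ (1.3 equiv), CH2Cl2/pH 7 buffer (10:1), 0 °C → rt
Reagents that add atoms: none
Why: Oxidative PMB ether cleavage under neutral buffered conditions leaves the TBS ether, Z-alkene and amide intact and avoids base-induced silyl migration.

Step 8
Reactants: 12 (R,Z)-9-[(tert-butyldimethylsilyl)oxy]-10-hydroxy-N-methoxy-N-methyldec-6-enamide
Product: 13 (R,Z)-9-[(tert-butyldimethylsilyl)oxy]-N-methoxy-N-methyl-10-oxodec-6-enamide
Conditions: Dess–Martin periodinane (1.3 equiv), CH2Cl2, 0 °C → rt; used crude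
Reagents that add atoms: none
Why: Dess–Martin oxidation gives the α-silyloxy aldehyde under non-basic conditions, so the adjacent stereocentre is not epimerised.

Step 9
Reactants: 13 (R,Z)-9-[(tert-butyldimethylsilyl)oxy]-N-methoxy-N-methyl-10-oxodec-6-enamide; 14 (triphenylphosphoranylidene)acetaldehyde
Product: 15 (R,6Z,10E)-9-[(tert-butyldimethylsilyl)oxy]-N-methoxy-N-methyl-12-oxododeca-6,10-dienamide
Conditions: 14 (1.5 equiv), toluene, 80 °C
Reagents that add atoms: none
Why: Wittig reaction with the stabilised formyl ylide gives the E-enal; the product enal is less electrophilic than the α-oxygenated aldehyde, so homologation stops after one unit.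

Step 10
Reactants: 16 (Z)-hex-3-en-1-ol
Product: 17 (Z)-1-iodohex-3-ene
Conditions: I2, PPh3, imidazole, CH2Cl2, 0 °C → rt
Reagents that add atoms: iodine, II
Why: Appel-type iodination of the primary alcohol by SN2 on the alkoxyphosphonium, without touching the Z-alkene.

Step 11
Reactants: 17 (Z)-1-iodohex-3-ene
Product: 18 (Z)-hex-3-en-1-yltriphenylphosphonium iodide
Conditions: PPh3 (1.1 equiv), MeCN, reflux
Reagents that add atoms: triphenylphosphine, c1ccc(cc1)P(c1ccccc1)c1ccccc1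
Why: SN2 quaternisation of triphenylphosphine by the primary iodide.

Step 12
Reactants: 18 (Z)-hex-3-en-1-yltriphenylphosphonium iodide; 15 (R,6Z,10E)-9-[(tert-butyldimethylsilyl)oxy]-N-methoxy-N-methyl-12-oxododeca-6,10-dienamide
Product: 20 (R,6Z,10E,12Z,15Z)-9-[(tert-butyldimethylsilyl)oxy]-N-methoxy-N-methyloctadeca-6,10,12,15-tetraenamide, via hexenylidene phosphorane 19 (not isolated)
Conditions: 18 (1.3 equiv), NaHMDS (1.25 equiv), THF, −78 → 0 °C; then 15, −78 → −20 °C
Reagents that add atoms: none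
Why: Z-selective Wittig olefination of the enal with a salt-free non-stabilised ylide builds the 10E,12Z-diene and brings in the 15Z alkene; the Weinreb amide does not react with the ylide at −78 °C.

Step 13
Reactants: 21 5-methoxybenzene-1,3-diol
Product: 22 1-methoxy-3,5-bis(methoxymethoxy)benzene
Conditions: MOMCl (2.5 equiv), iPr2NEt, CH2Cl2, 0 °C → rt
Reagents that add atoms: chloromethyl methyl ether, COCCl
Why: O-alkylation of both phenols installs two MOM groups that direct the following metalation.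

Step 14
Reactants: 22 1-methoxy-3,5-bis(methoxymethoxy)benzene
Product: 24 2-bromo-5-methoxy-1,3-bis(methoxymethoxy)benzene, via aryllithium 23 (not isolated)
Conditions: n-BuLi (1.1 equiv), THF, 0 °C → rt, 1 h; then BrCCl2CCl2Br, −78 °C → rt
Reagents that add atoms: 1,2-dibromo-1,1,2,2-tetrachloroethane, BrC(Cl)(Cl)C(Cl)(Cl)Br
Why: Directed ortho-metalation occurs at the position flanked by the two cooperating OMOM groups, and the aryllithium is brominated by the electrophilic bromine source.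

Step 15
Reactants: 24 2-bromo-5-methoxy-1,3-bis(methoxymethoxy)benzene
Product: 25 2-bromo-5-methoxybenzene-1,3-diol
Conditions: 3 M HCl, MeOH, 50 °C
Reagents that add atoms: none
Why: Acid-catalysed acetal methanolysis removes both MOM groups on a robust arene, long before any acid-sensitive polyene exists.

Step 16
Reactants: 25 2-bromo-5-methoxybenzene-1,3-diol
Product: 26 1,3-bis(allyloxy)-2-bromo-5-methoxybenzene
Conditions: allyl bromide (2.5 equiv), K2CO3, DMF, 50 °C
Reagents that add atoms: allyl bromide, C=CCBr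
Why: Williamson O-allylation gives phenol protecting groups that survive organolithium chemistry and are later removed under neutral Pd(0) conditions.

Step 17
Reactants: 26 1,3-bis(allyloxy)-2-bromo-5-methoxybenzene; 20 (R,6Z,10E,12Z,15Z)-9-[(tert-butyldimethylsilyl)oxy]-N-methoxy-N-methyloctadeca-6,10,12,15-tetraenamide
Product: 28 (R,6Z,10E,12Z,15Z)-1-[2,6-bis(allyloxy)-4-methoxyphenyl]-9-[(tert-butyldimethylsilyl)oxy]octadeca-6,10,12,15-tetraen-1-one, via aryllithium 27 (not isolated)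
Conditions: 26 (2 equiv), n-BuLi (1.9 equiv), THF, −78 °C, 20 min; then 20, −78 → −40 °C; sat. NH4Cl
Reagents that add atoms: none
Why: Bromine–lithium exchange followed by Weinreb ketone synthesis: the chelated tetrahedral intermediate prevents over-addition and collapses to the aryl ketone on work-up.

Step 18
Reactants: 28 (R,6Z,10E,12Z,15Z)-1-[2,6-bis(allyloxy)-4-methoxyphenyl]-9-[(tert-butyldimethylsilyl)oxy]octadeca-6,10,12,15-tetraen-1-one
Product: 29 (R,6Z,10E,12Z,15Z)-9-[(tert-butyldimethylsilyl)oxy]-1-(2,6-dihydroxy-4-methoxyphenyl)octadeca-6,10,12,15-tetraen-1-one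
Conditions: Pd(PPh3)4 (5 mol %), morpholine (10 equiv), degassed THF, rt, dark
Reagents that add atoms: none
Why: Tsuji–Trost deallylation: Pd(0) ionises only the aryl allyl ethers (ortho-acyl phenoxide leaving groups) and morpholine traps the π-allyl, while the allylic silyl ether and the alkenes stay untouched.

Step 19
Reactants: 29 (R,6Z,10E,12Z,15Z)-9-[(tert-butyldimethylsilyl)oxy]-1-(2,6-dihydroxy-4-methoxyphenyl)octadeca-6,10,12,15-tetraen-1-one
Product: 30 (R,6Z,10E,12Z,15Z)-1-(2,6-dihydroxy-4-methoxyphenyl)-9-hydroxyoctadeca-6,10,12,15-tetraen-1-one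
Conditions: TBAF (5 equiv), AcOH (3 equiv), THF, 0 °C → rt
Reagents that add atoms: none
Why: Fluoride-mediated desilylation under buffered, non-acidic conditions frees the dienylic alcohol without ionisation or double-bond migration.

**Compound list**

1 | ethyl 4-chloro-3-oxobutanoate | CCOC(=O)CC(=O)CCl | starting material
2 | 4-methoxybenzyl alcohol | COc1ccc(CO)cc1 | starting material
3 | ethyl 4-[(4-methoxybenzyl)oxy]-3-oxobutanoate | CCOC(=O)CC(=O)COCc1ccc(OC)cc1 | intermediate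
4 | ethyl (R)-3-hydroxy-4-[(4-methoxybenzyl)oxy]butanoate | CCOC(=O)C[C@@H](O)COCc1ccc(OC)cc1 | intermediate
5 | ethyl (R)-3-[(tert-butyldimethylsilyl)oxy]-4-[(4-methoxybenzyl)oxy]butanoate | CCOC(=O)C[C@@H](O[Si](C)(C)C(C)(C)C)COCc1ccc(OC)cc1 | intermediate
6 | (R)-3-[(tert-butyldimethylsilyl)oxy]-4-[(4-methoxybenzyl)oxy]butanal | O=CC[C@@H](O[Si](C)(C)C(C)(C)C)COCc1ccc(OC)cc1 | intermediate
7 | (5-carboxypentyl)triphenylphosphonium bromide | OC(=O)CCCCC[P+](c1ccccc1)(c1ccccc1)c1ccccc1.[Br-] | starting material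
8 | sodium 6-(triphenylphosphoranylidene)hexanoate | [Na+].[O-]C(=O)CCCCC=P(c1ccccc1)(c1ccccc1)c1ccccc1 | intermediate
9 | (R,Z)-9-[(tert-butyldimethylsilyl)oxy]-10-[(4-methoxybenzyl)oxy]dec-6-enoic acid | OC(=O)CCCC/C=C\C[C@@H](O[Si](C)(C)C(C)(C)C)COCc1ccc(OC)cc1 | intermediate
10 | (R,Z)-9-[(tert-butyldimethylsilyl)oxy]-1-(1H-imidazol-1-yl)-10-[(4-methoxybenzyl)oxy]dec-6-en-1-one | O=C(CCCC/C=C\C[C@@H](O[Si](C)(C)C(C)(C)C)COCc1ccc(OC)cc1)n1ccnc1 | intermediate
11 | (R,Z)-9-[(tert-butyldimethylsilyl)oxy]-N-methoxy-10-[(4-methoxybenzyl)oxy]-N-methyldec-6-enamide | CON(C)C(=O)CCCC/C=C\C[C@@H](O[Si](C)(C)C(C)(C)C)COCc1ccc(OC)cc1 | intermediate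
12 | (R,Z)-9-[(tert-butyldimethylsilyl)oxy]-10-hydroxy-N-methoxy-N-methyldec-6-enamide | CON(C)C(=O)CCCC/C=C\C[C@@H](O[Si](C)(C)C(C)(C)C)CO | intermediate
13 | (R,Z)-9-[(tert-butyldimethylsilyl)oxy]-N-methoxy-N-methyl-10-oxodec-6-enamide | CON(C)C(=O)CCCC/C=C\C[C@@H](O[Si](C)(C)C(C)(C)C)C=O | intermediate
14 | (triphenylphosphoranylidene)acetaldehyde | O=CC=P(c1ccccc1)(c1ccccc1)c1ccccc1 | starting material
15 | (R,6Z,10E)-9-[(tert-butyldimethylsilyl)oxy]-N-methoxy-N-methyl-12-oxododeca-6,10-dienamide | CON(C)C(=O)CCCC/C=C\C[C@@H](O[Si](C)(C)C(C)(C)C)/C=C/C=O | intermediate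
16 | (Z)-hex-3-en-1-ol | CC/C=C\CCO | starting material
17 | (Z)-1-iodohex-3-ene | CC/C=C\CCI | intermediate
18 | (Z)-hex-3-en-1-yltriphenylphosphonium iodide | CC/C=C\CC[P+](c1ccccc1)(c1ccccc1)c1ccccc1.[I-] | intermediate
19 | (Z)-hex-3-en-1-ylidenetriphenylphosphorane | CC/C=C\CC=P(c1ccccc1)(c1ccccc1)c1ccccc1 | intermediate
20 | (R,6Z,10E,12Z,15Z)-9-[(tert-butyldimethylsilyl)oxy]-N-methoxy-N-methyloctadeca-6,10,12,15-tetraenamide | CC/C=C\C/C=C\C=C\[C@H](O[Si](C)(C)C(C)(C)C)C/C=C\CCCCC(=O)N(C)OC | intermediate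
21 | 5-methoxybenzene-1,3-diol | COc1cc(O)cc(O)c1 | starting material
22 | 1-methoxy-3,5-bis(methoxymethoxy)benzene | COCOc1cc(OC)cc(OCOC)c1 | intermediate
23 | [4-methoxy-2,6-bis(methoxymethoxy)phenyl]lithium | [Li]c1c(OCOC)cc(OC)cc1OCOC | intermediate
24 | 2-bromo-5-methoxy-1,3-bis(methoxymethoxy)benzene | COCOc1cc(OC)cc(OCOC)c1Br | intermediate
25 | 2-bromo-5-methoxybenzene-1,3-diol | COc1cc(O)c(Br)c(O)c1 | intermediate
26 | 1,3-bis(allyloxy)-2-bromo-5-methoxybenzene | C=CCOc1cc(OC)cc(OCC=C)c1Br | intermediate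
27 | [2,6-bis(allyloxy)-4-methoxyphenyl]lithium | [Li]c1c(OCC=C)cc(OC)cc1OCC=C | intermediate
28 | (R,6Z,10E,12Z,15Z)-1-[2,6-bis(allyloxy)-4-methoxyphenyl]-9-[(tert-butyldimethylsilyl)oxy]octadeca-6,10,12,15-tetraen-1-one | CC/C=C\C/C=C\C=C\[C@H](O[Si](C)(C)C(C)(C)C)C/C=C\CCCCC(=O)c1c(OCC=C)cc(OC)cc1OCC=C | intermediate
29 | (R,6Z,10E,12Z,15Z)-9-[(tert-butyldimethylsilyl)oxy]-1-(2,6-dihydroxy-4-methoxyphenyl)octadeca-6,10,12,15-tetraen-1-one | CC/C=C\C/C=C\C=C\[C@H](O[Si](C)(C)C(C)(C)C)C/C=C\CCCCC(=O)c1c(O)cc(OC)cc1O | intermediate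
30 | (R,6Z,10E,12Z,15Z)-1-(2,6-dihydroxy-4-methoxyphenyl)-9-hydroxyoctadeca-6,10,12,15-tetraen-1-one | CC/C=C\C/C=C\C=C\[C@H](O)C/C=C\CCCCC(=O)c1c(O)cc(OC)cc1O | target

**Totals**
Total step count: 19. Longest linear sequence: 13 steps (steps 1–9, 12, 17, 18, 19, from ethyl 4-chloro-3-oxobutanoate).

**Three steps most likely to fail, with fallbacks**

Step 12 (Z-selective Wittig on enal 15; the 12Z/12E ratio may be hard to purify). The fallback sets out from aldehyde 13 and comes back at 20, bypassing steps 9 and 12. Takai iodo-olefination of 13 (CrCl2, CHI3, THF, 0 °C) gives the (E)-vinyl iodide (R,6Z,10E)-9-[(tert-butyldimethylsilyl)oxy]-11-iodo-N-methoxy-N-methylundeca-6,10-dienamide F1. In parallel, commercial (Z)-pent-2-en-1-ol is converted with PBr3 (Et2O, 0 °C) into (Z)-1-bromopent-2-ene F2, which with ethynylmagnesium bromide and catalytic CuCl (THF) gives (Z)-hept-4-en-1-yne F3. Sonogashira coupling of F1 with F3 (Pd(PPh3)4, CuI, piperidine, rt) gives the enyne (R,6Z,10E,15Z)-9-[(tert-butyldimethylsilyl)oxy]-N-methoxy-N-methyloctadeca-6,10,15-trien-12-ynamide F4. Activated zinc (Zn(Cu/Ag), MeOH/H2O, 40 °C) reduces only its conjugated triple bond, cis, to give 20.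

Step 17 (hindered aryllithium 27 on the Weinreb amide; enolisation or sluggish addition on the most valuable intermediate). The fallback sets out from 20 and 26 and comes back at 28. DIBAL-H (THF, −78 °C) reduces 20 to the aldehyde (R,6Z,10E,12Z,15Z)-9-[(tert-butyldimethylsilyl)oxy]octadeca-6,10,12,15-tetraenal F5. Bromide 26 with Mg turnings and LiCl in THF gives [2,6-bis(allyloxy)-4-methoxyphenyl]magnesium bromide F6, which is inert toward its own allyl ethers. Addition of F6 to F5 at −40 °C gives the benzylic alcohol 1-[2,6-bis(allyloxy)-4-methoxyphenyl]-9-[(tert-butyldimethylsilyl)oxy]octadeca-6,10,12,15-tetraen-1-ol F7 (both C1 epimers, which does not matter). Dess–Martin periodinane (CH2Cl2, 0 °C) oxidises it at once to 28.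

Step 18 (Pd(0) deallylation next to a skipped and conjugated polyene; risk of isomerisation or stalling). The fallback sets out from 20 and 22 and comes back at 29, so steps 14–18 are not needed. Aryllithium 23, made from 22 with n-BuLi as in step 14 but without the bromine quench, is added to 20 (THF, −78 → −40 °C) to give the bis-MOM ketone (R,6Z,10E,12Z,15Z)-9-[(tert-butyldimethylsilyl)oxy]-1-[4-methoxy-2,6-bis(methoxymethoxy)phenyl]octadeca-6,10,12,15-tetraen-1-one F8. TMSOTf with 2,2′-bipyridyl (CH2Cl2, 0 °C) exchanges the aryl MOM ethers for aryl TMS ethers, giving the bis(trimethylsilyl) ether F9 under non-acidic conditions. F9 hydrolyses on aqueous work-up to 29.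

**Further compounds**

F1 | step 12 | (R,6Z,10E)-9-[(tert-butyldimethylsilyl)oxy]-11-iodo-N-methoxy-N-methylundeca-6,10-dienamide | CON(C)C(=O)CCCC/C=C\C[C@@H](O[Si](C)(C)C(C)(C)C)/C=C/I
F2 | step 12 | (Z)-1-bromopent-2-ene | CC/C=C\CBr
F3 | step 12 | (Z)-hept-4-en-1-yne | CC/C=C\CC#C
F4 | step 12 | (R,6Z,10E,15Z)-9-[(tert-butyldimethylsilyl)oxy]-N-methoxy-N-methyloctadeca-6,10,15-trien-12-ynamide | CC/C=C\CC#C/C=C/[C@H](O[Si](C)(C)C(C)(C)C)C/C=C\CCCCC(=O)N(C)OC
F5 | step 17 | (R,6Z,10E,12Z,15Z)-9-[(tert-butyldimethylsilyl)oxy]octadeca-6,10,12,15-tetraenal | CC/C=C\C/C=C\C=C\[C@H](O[Si](C)(C)C(C)(C)C)C/C=C\CCCCC=O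
F6 | step 17 | [2,6-bis(allyloxy)-4-methoxyphenyl]magnesium bromide | Br[Mg]c1c(OCC=C)cc(OC)cc1OCC=C
F7 | step 17 | (9R,6Z,10E,12Z,15Z)-1-[2,6-bis(allyloxy)-4-methoxyphenyl]-9-[(tert-butyldimethylsilyl)oxy]octadeca-6,10,12,15-tetraen-1-ol (both C1 epimers) | CC/C=C\C/C=C\C=C\[C@H](O[Si](C)(C)C(C)(C)C)C/C=C\CCCCC(O)c1c(OCC=C)cc(OC)cc1OCC=C
F8 | step 18 | (R,6Z,10E,12Z,15Z)-9-[(tert-butyldimethylsilyl)oxy]-1-[4-methoxy-2,6-bis(methoxymethoxy)phenyl]octadeca-6,10,12,15-tetraen-1-one | CC/C=C\C/C=C\C=C\[C@H](O[Si](C)(C)C(C)(C)C)C/C=C\CCCCC(=O)c1c(OCOC)cc(OC)cc1OCOC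
F9 | step 18 | (R,6Z,10E,12Z,15Z)-9-[(tert-butyldimethylsilyl)oxy]-1-[4-methoxy-2,6-bis(trimethylsilyloxy)phenyl]octadeca-6,10,12,15-tetraen-1-one | CC/C=C\C/C=C\C=C\[C@H](O[Si](C)(C)C(C)(C)C)C/C=C\CCCCC(=O)c1c(O[Si](C)(C)C)cc(OC)cc1O[Si](C)(C)C
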